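**Plan**
1. Retrosynthetic cuts, in order: (i) the 7-OH / C-8 acyl / 1,2-diketone array is folded back, with one extra carbon, into the γ-pyranone of an isoflavone (genistein); (ii) C-3–C-4 is taken back to an alkene; (iii) C-4–C-4a is cut to an aryl propargyl ether; (iv) O-1–C-2 is cut to the genistein 5-OH and a 1-arylpropargylic alcohol.
2. Forward order: 7,4'-di-O-MOM-genistein and the (R)-propargylic alcohol are joined by Mitsunobu etherification; Au(I) 6-endo-dig hydroarylation closes the dihydropyran ring; the alkene is hydrogenated; ozonolysis opens the temporary pyranone to the diketone plus an O-formate; one acidic step removes all protecting groups.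
3. Stereochemistry: the single stereocentre C-2 comes from a lipase-resolved (R)-carbinol, is inverted once to (S) in the Mitsunobu step and is not touched afterwards.
4. Enabling feature: in the A ring, C-4a is the only hydrogen-bearing carbon ortho to O-1 (the other ortho carbon, C-8, carries the acyl group), and it lies between O-1 and O-5 and para to O-7. C-8–CO–CO–Ar together with O-7 is an oxidatively opened isoflavone pyranone. Genistein therefore supplies this half with O-7 and the diketone masked in one temporary ring, O-1 as the only free phenol, and C-4a as the only carbon its propargyl ether can reach.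

Key step: step 5

Remark: the target is the (2S)-flavan. Locants of the isoflavone-stage compounds follow genistein numbering (genistein O-5, C-6, 7-O, O-1, C-4a become O-1, C-4a, 5-O, 7-O, C-8 of the target). Compound 3 is taken as a catalogue item.

**Step 1**
Reactants: 1 genistein
Product: 2 5-hydroxy-7-(methoxymethoxy)-3-[4-(methoxymethoxy)phenyl]-4H-chromen-4-one (7,4'-di-O-MOM-genistein)
Conditions: MOMCl (2.2 equiv), iPr2NEt (3 equiv), DMF, 0 °C → rt
Reagents that add atoms: chloromethyl methyl ether, COCCl
Why: Selective O-alkylation (MOM protection) of the two acidic, unhindered phenols should occur, while the 5-OH, held in a six-membered hydrogen bond to the C-4 carbonyl, stays free as the future ether oxygen O-1.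

**Step 2**
Reactants: 3 tert-butyl 4-formylphenyl carbonate; 4 ethynylmagnesium bromide
Product: 6 rac-1-[4-(tert-butoxycarbonyloxy)phenyl]prop-2-yn-1-yl acetate, via bromomagnesium propargylic alkoxide 5 (not isolated)
Conditions: THF, −78 °C; then Ac2O (1.5 equiv), −78 → 0 °C
Reagents that add atoms: acetic anhydride, CC(=O)OC(C)=O
Why: Grignard 1,2-addition of the acetylide to the aldehyde (the hindered aryl tert-butyl carbonate should survive at −78 °C) is followed by in-flask O-acetylation of the magnesium alkoxide; the carbinol centre is deliberately formed racemic.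

**Step 3**
Reactants: 6 rac-1-[4-(tert-butoxycarbonyloxy)phenyl]prop-2-yn-1-yl acetate
Product: 7 tert-butyl 4-[(1R)-1-hydroxyprop-2-yn-1-yl]phenyl carbonate
Conditions: immobilised Candida antarctica lipase B (Novozym 435), n-BuOH (3 equiv), MTBE, 30 °C, stopped just short of half conversion; chromatography
Reagents that add atoms: none
Why: Lipase-catalysed enantioselective alcoholysis (kinetic resolution of a secondary acetate) follows the enzyme's empirical size rule (large aryl, medium ethynyl), so the (R)-acetate should react fast and release the (R)-alcohol while the (S)-acetate of 6 stays behind and is separated, which sets the only stereocentre of the route.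

**Step 4**
Reactants: 2 7,4'-di-O-MOM-genistein; 7 tert-butyl 4-[(1R)-1-hydroxyprop-2-yn-1-yl]phenyl carbonate
Product: 8 tert-butyl 4-[(1S)-1-({7-(methoxymethoxy)-3-[4-(methoxymethoxy)phenyl]-4-oxo-4H-chromen-5-yl}oxy)prop-2-yn-1-yl]phenyl carbonate
Conditions: PPh3 (1.5 equiv), DIAD (1.5 equiv), toluene (concentrated), 0 °C → rt
Reagents that add atoms: none
Why: Mitsunobu etherification should proceed by SN2 attack of the only acidic OH (the 5-phenol) on the oxyphosphonium ion with inversion, (R)-carbinol to (S)-aryl ether, and the electron-poor carbonate on the aryl group disfavours benzylic ionisation that would erode the configuration.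

**Step 5**
Reactants: 8 the (S)-aryl propargyl ether
Product: 9 tert-butyl 4-[(2S)-5-(methoxymethoxy)-9-[4-(methoxymethoxy)phenyl]-10-oxo-2H,10H-pyrano[2,3-f]chromen-2-yl]phenyl carbonate
Conditions: [(JohnPhos)Au(MeCN)]SbF6 (3 mol%), CH2Cl2, 0 °C → rt, dark
Reagents that add atoms: none
Why: Cationic gold(I) binds the terminal alkyne as a π-acid, and C-6 of the isoflavone (future C-4a), the most electron-rich ring carbon because it is ortho to O-5 and O-7 and para to the pyranone oxygen, attacks the terminal alkyne carbon anti to gold to give a vinyl-gold arenium ion that rearomatises and protodeaurates. The closest known reaction type is the gold(I)-catalysed intramolecular hydroarylation (cycloisomerisation) of aryl propargyl ethers to 2H-chromenes. The dihydropyran ring is closed in the 6-endo-dig mode, which terminal aryl propargyl ethers prefer over 5-exo-dig attack at the internal alkyne carbon. No new stereocentre is formed and the existing one is a spectator, because the O–C-2 bond is never broken (unlike in a thermal propargyl Claisen sequence) and the electron-poor carbonate on the 2-aryl group disfavours ionisation under the mildly Lewis-acidic conditions. The step needs site selectivity, and the substrate secures it: of the two carbons ortho to the ether oxygen, C-4a of the isoflavone is quaternary (part of the temporary pyranone) and only C-6 bears hydrogen, while C-8 and the chromone carbonyl oxygen could only close strained or seven-membered rings.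

**Step 6**
Reactants: 9 the pyrano-fused isoflavone (flav-3-ene)
Product: 10 tert-butyl 4-[(2S)-5-(methoxymethoxy)-9-[4-(methoxymethoxy)phenyl]-10-oxo-3,4-dihydro-2H,10H-pyrano[2,3-f]chromen-2-yl]phenyl carbonate
Conditions: H2 (1 atm), 5% Pd/C, EtOAc, rt, stopped after uptake of 1 equiv
Reagents that add atoms: none
Why: Heterogeneous catalytic hydrogenation should reduce the cis-disubstituted styrenic alkene much faster than the trisubstituted push–pull C-2=C-3 bond of the isoflavone, and MOM ethers and the tert-butyl carbonate are inert to H2/Pd.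

**Step 7**
Reactants: 10 the flavan-fused isoflavone
Product: 12 (2S)-2-[4-(tert-butoxycarbonyloxy)phenyl]-5-(methoxymethoxy)-8-{[4-(methoxymethoxy)phenyl](oxo)acetyl}-3,4-dihydro-2H-chromen-7-yl formate, via methoxy hydroperoxide 11 (not isolated)
Conditions: O3, CH2Cl2/MeOH (4:1), −78 °C, Sudan Red 7B end point; then Me2S, −78 °C → rt
Reagents that add atoms: ozone, [O-][O+]=O
Why: Ozonolysis of the enol-ether C-2=C-3 bond, the only non-aromatic C=C left, should turn isoflavone C-3 into the second ketone of the 1,2-diketone and C-2 into a formate on the phenol oxygen, which removes the temporary pyranone ring; Me2S reduces the methanol-trapped hydroperoxide.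

**Step 8**
Reactants: 12 the protected diketone formate
Product: 13 1-[(2S)-5,7-dihydroxy-2-(4-hydroxyphenyl)-3,4-dihydro-2H-chromen-8-yl]-2-(4-hydroxyphenyl)ethane-1,2-dione (target)
Conditions: HCl (3 M) in MeOH/THF (1:1), 40 °C
Reagents that add atoms: none
Why: Acid-catalysed acetal cleavage of both MOM ethers, acidolysis of the aryl tert-butyl carbonate and methanolysis of the aryl formate should occur in one operation, and acid is chosen because base would invite benzilic acid rearrangement of the diketone and quinone-methide epimerisation at C-2 once the 4'-OH is free.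

**Compound list**
1 | genistein, 5,7-dihydroxy-3-(4-hydroxyphenyl)-4H-chromen-4-one | O=c1c(-c2ccc(O)cc2)coc2cc(O)cc(O)c12 | starting material
2 | 5-hydroxy-7-(methoxymethoxy)-3-[4-(methoxymethoxy)phenyl]-4H-chromen-4-one | O=c1c(-c2ccc(OCOC)cc2)coc2cc(OCOC)cc(O)c12 | intermediate
3 | tert-butyl 4-formylphenyl carbonate | O=Cc1ccc(OC(=O)OC(C)(C)C)cc1 | starting material
4 | ethynylmagnesium bromide | C#C[Mg]Br | starting material
5 | bromomagnesium 1-[4-(tert-butoxycarbonyloxy)phenyl]prop-2-yn-1-olate, racemic (not isolated) | C#CC(O[Mg]Br)c1ccc(OC(=O)OC(C)(C)C)cc1 | intermediate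
6 | rac-1-[4-(tert-butoxycarbonyloxy)phenyl]prop-2-yn-1-yl acetate | CC(=O)OC(C#C)c1ccc(OC(=O)OC(C)(C)C)cc1 | intermediate
7 | tert-butyl 4-[(1R)-1-hydroxyprop-2-yn-1-yl]phenyl carbonate | C#C[C@@H](O)c1ccc(OC(=O)OC(C)(C)C)cc1 | intermediate
8 | tert-butyl 4-[(1S)-1-({7-(methoxymethoxy)-3-[4-(methoxymethoxy)phenyl]-4-oxo-4H-chromen-5-yl}oxy)prop-2-yn-1-yl]phenyl carbonate | O=c1c(-c2ccc(OCOC)cc2)coc2cc(OCOC)cc(O[C@@H](C#C)c3ccc(OC(=O)OC(C)(C)C)cc3)c12 | intermediate
9 | tert-butyl 4-[(2S)-5-(methoxymethoxy)-9-[4-(methoxymethoxy)phenyl]-10-oxo-2H,10H-pyrano[2,3-f]chromen-2-yl]phenyl carbonate | O=c1c(-c2ccc(OCOC)cc2)coc2cc(OCOC)c3c(c12)O[C@H](c1ccc(OC(=O)OC(C)(C)C)cc1)C=C3 | intermediate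
10 | tert-butyl 4-[(2S)-5-(methoxymethoxy)-9-[4-(methoxymethoxy)phenyl]-10-oxo-3,4-dihydro-2H,10H-pyrano[2,3-f]chromen-2-yl]phenyl carbonate | O=c1c(-c2ccc(OCOC)cc2)coc2cc(OCOC)c3c(c12)O[C@H](c1ccc(OC(=O)OC(C)(C)C)cc1)CC3 | intermediate
11 | (2S)-2-[4-(tert-butoxycarbonyloxy)phenyl]-8-{2-hydroperoxy-2-methoxy-2-[4-(methoxymethoxy)phenyl]acetyl}-5-(methoxymethoxy)-3,4-dihydro-2H-chromen-7-yl formate, mixture at the peroxy carbon (not isolated) | COC(OO)(C(=O)c1c(OC=O)cc(OCOC)c2c1O[C@H](c1ccc(OC(=O)OC(C)(C)C)cc1)CC2)c1ccc(OCOC)cc1 | intermediate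
12 | (2S)-2-[4-(tert-butoxycarbonyloxy)phenyl]-5-(methoxymethoxy)-8-{[4-(methoxymethoxy)phenyl](oxo)acetyl}-3,4-dihydro-2H-chromen-7-yl formate | O=C(C(=O)c1c(OC=O)cc(OCOC)c2c1O[C@H](c1ccc(OC(=O)OC(C)(C)C)cc1)CC2)c1ccc(OCOC)cc1 | intermediate
13 | 1-[(2S)-5,7-dihydroxy-2-(4-hydroxyphenyl)-3,4-dihydro-2H-chromen-8-yl]-2-(4-hydroxyphenyl)ethane-1,2-dione | O=C(C(=O)c1c(O)cc(O)c2c1O[C@H](c1ccc(O)cc1)CC2)c1ccc(O)cc1 | target

**Totals and risks**
Total step count: 8. Longest linear sequence: 7 steps (steps 2–8, from 3 and 4 to 13).

Steps most likely to fail: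

1. Step 4. The hydrogen-bonded, hindered 5-OH may capture the oxyphosphonium ion too slowly, so that the hydrazide anion is alkylated instead and partial ionisation lowers the enantiopurity. The fallback replaces SN2 inversion by an enantioconvergent copper-catalysed propargylic etherification through a copper allenylidene. It sets out from phenol 2 and the racemic acetate 6 (Cu(OTf)2, chiral pybox ligand with the antipode chosen for the (S)-ether, iPr2NEt, −10 °C) and comes back to the route at 8. It makes no new compound (F0), and step 3 is then not needed.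

2. Step 5. The enantiopurity may erode through reversible C–O ionisation or a propargyl-Claisen-type leak, and some 5-exo closure may compete. The fallback changes the activation from a π-acid to an iodonium ion. It sets out from 8, which on treatment with bis(pyridine)iodonium tetrafluoroborate and HBF4·OEt2 in CH2Cl2 at −78 °C should undergo 6-endo-dig iodoarylation to tert-butyl 4-[(2R)-3-iodo-5-(methoxymethoxy)-9-[4-(methoxymethoxy)phenyl]-10-oxo-2H,10H-pyrano[2,3-f]chromen-2-yl]phenyl carbonate F1 (same spatial arrangement as 9; the descriptor changes because iodine raises the rank of C-3). Hydrogenation over Pd/C with Et3N in EtOAc should then saturate the alkene and remove the iodine, and the fallback comes back at 10.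

3. Step 7. Ozone may also attack the MOM-oxygenated aromatic rings or over-oxidise the product before the push–pull alkene is consumed. The fallback avoids ozone. It sets out from 10, which with dimethyldioxirane in acetone at 0 °C should give the epoxide of the isoflavone C-2=C-3 bond, tert-butyl 4-[(2S)-8,9-epoxy-5-(methoxymethoxy)-9-[4-(methoxymethoxy)phenyl]-10-oxo-3,4,8,9-tetrahydro-2H,10H-pyrano[2,3-f]chromen-2-yl]phenyl carbonate F2. Periodic acid in aqueous THF should hydrolyse this acetal-type epoxide to the 2,3-diol and cleave it to ketone plus formate, and the fallback comes back at 12.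

**Further compounds**
F0 | step 4 | none | none
F1 | step 5 | tert-butyl 4-[(2R)-3-iodo-5-(methoxymethoxy)-9-[4-(methoxymethoxy)phenyl]-10-oxo-2H,10H-pyrano[2,3-f]chromen-2-yl]phenyl carbonate | O=c1c(-c2ccc(OCOC)cc2)coc2cc(OCOC)c3c(c12)O[C@H](c1ccc(OC(=O)OC(C)(C)C)cc1)C(I)=C3
F2 | step 7 | tert-butyl 4-[(2S)-8,9-epoxy-5-(methoxymethoxy)-9-[4-(methoxymethoxy)phenyl]-10-oxo-3,4,8,9-tetrahydro-2H,10H-pyrano[2,3-f]chromen-2-yl]phenyl carbonate (epoxide diastereomers) | O=C1c2c(OC3OC13c1ccc(OCOC)cc1)cc(OCOC)c1c2O[C@H](c2ccc(OC(=O)OC(C)(C)C)cc2)CC1
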